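The polyene is cut at C7=C8 and C7'=C8' into crocetindialdehyde and two cyclogeranyl phosphonium salts of opposite ring configuration, (2R) for the prenyl ring and (2'S) for the diol ring. Each ring comes from an acyclic (E)-4-methoxy-1,5-dien-3-ol carrying a remote methyl ketone. In one pot an anionic oxy-Cope rearrangement joins the gem-dimethyl carbon C1 to the stereocentre C2, and the aldehyde it releases then condenses through C6 with the C5 ketone, closing the cyclohexene at its tetrasubstituted C5=C6 bond. The step exploits the C1(quaternary)–C2(tertiary) junction next to a two-carbon side chain; the glycol stereocentres, set by alkoxyallylboration with either pinene antipode, are consumed.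

Key step: step 3

Assumption: all-E crocetindialdehyde (25) and both antipodes of Ipc2BOMe are bought; steps 8–10 repeat steps 1–3 in the mirror-image series, because the two rings of the target have opposite configuration.

Step 1
Reactants: 1 3-methylbut-2-enal; 2 allyl methyl ether
Product: 4 (3R,4R)-3-methoxy-6-methylhepta-1,5-dien-4-ol, via methoxyallylborane 3 (not isolated)
Conditions: 2, s-BuLi, THF, −78 °C; (−)-Ipc2BOMe; BF3·OEt2; then 1, −78 °C; NaOH, H2O2
Reagents that add atoms: none
Why: Asymmetric alkoxyallylboration through a closed six-membered chair transition state: the (Z)-γ-methoxyallyl geometry should give the syn glycol ether and the isopinocampheyl groups derived from (+)-α-pinene should send the allyl unit to the si face of the aldehyde, which sets both new stereocentres as (3R,4R).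

Step 2
Reactants: 4 (3R,4R)-3-methoxy-6-methylhepta-1,5-dien-4-ol; 5 hex-5-en-2-one
Product: 6 (5E,7R,8R)-8-hydroxy-7-methoxy-10-methylundeca-5,9-dien-2-one
Conditions: second-generation Grubbs catalyst RuCl2(=CHPh)(PCy3)(H2IMes) (cat.), 5 (excess), CH2Cl2, 40 °C
Reagents that add atoms: none
Why: Olefin cross-metathesis of the monosubstituted alkene of 4 with the terminal alkene of 5 should give the (E)-disubstituted alkene while the trisubstituted alkene stays inert; no stereocentre is formed, but the minor (Z) isomer has to be removed by chromatography because it would lead to the opposite ring configuration in step 3.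

Step 3
Reactants: 6 (5E,7R,8R)-8-hydroxy-7-methoxy-10-methylundeca-5,9-dien-2-one
Product: 9 (5S)-2,6,6-trimethyl-5-(2-oxoethyl)cyclohex-1-ene-1-carbaldehyde, via keto aldehyde 7 (not isolated), via enol ether enal 8 (not isolated)
Conditions: KH, 18-crown-6, THF, 0 °C to rt; then AcOH, piperidine, 60 °C; then 1 M HCl, rt
Reagents that add atoms: water, O
Why: KH gives the C8 potassium alkoxide (and the ketone enolate), whose anionic oxy-Cope rearrangement, a [3,3] shift through a chair, forms the bond between the gem-dimethyl carbon and the future ring stereocentre and leaves an aldehyde enolate and an (E)-enol ether; after the AcOH quench the piperidine enamine of aldehyde 7 adds to the methyl ketone and loses water, so the second bond arises as the tetrasubstituted ring alkene, and dilute acid finally unmasks the side-chain aldehyde. The closest known reaction types are the anionic oxy-Cope rearrangement of 1,5-dien-3-ols and the amine-salt cyclisation of keto aldehydes to 2-methylcycloalk-1-ene carbaldehydes. The six-membered ring closes in the 6-(enolexo)-exo-trig mode. The single new stereocentre is controlled by chirality transfer from the (7R,8R) glycol and the (5E) alkene: only the chair with oxido and methoxy groups equatorial avoids the axial methyl of the isopropylidene terminus, and it should give (5S), while the two glycol centres disappear. The step needs the [3,3] shift to win over alkoxide fragmentation and the aldehyde-enamine aldol mode to win over the five-membered modes; the non-stabilised methoxyallyl leaving group disfavours fragmentation, and the enol ether keeps the second aldehyde masked until the ring is closed.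

Step 4
Reactants: 9 (5S)-2,6,6-trimethyl-5-(2-oxoethyl)cyclohex-1-ene-1-carbaldehyde
Product: 10 (5S)-2,6,6-trimethyl-5-(prop-2-en-1-yl)cyclohex-1-ene-1-carbaldehyde
Conditions: Ph3PCH3Br, n-BuLi, THF, 0 °C; then 9, −78 °C
Reagents that add atoms: methyltriphenylphosphonium bromide, C[P+](c1ccccc1)(c1ccccc1)c1ccccc1.[Br-]
Why: Wittig methylenation: at −78 °C the unstabilised ylide should take the unhindered aliphatic aldehyde and leave the conjugated, doubly flanked ring aldehyde alone; no stereocentre is formed and the existing one is not enolisable.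

Step 5
Reactants: 10 (5S)-2,6,6-trimethyl-5-(prop-2-en-1-yl)cyclohex-1-ene-1-carbaldehyde; 11 2-methylidenepropane-1,3-diyl diacetate
Product: 12 2-{2-[(1S)-3-formyl-2,2,4-trimethylcyclohex-3-en-1-yl]ethylidene}propane-1,3-diyl diacetate
Conditions: second-generation Hoveyda–Grubbs catalyst RuCl2(=CH-C6H4-2-OiPr)(H2IMes) (cat.), 11 (excess), CH2Cl2, 40 °C
Reagents that add atoms: none
Why: Olefin cross-metathesis of the allyl group with an excess of the 1,1-disubstituted alkene 11 should give the trisubstituted alkene, free of E/Z isomerism because its two CH2OAc arms are identical; the tetrasubstituted ring alkene cannot take part and no stereocentre is formed.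

Step 6
Reactants: 12 2-{2-[(1S)-3-formyl-2,2,4-trimethylcyclohex-3-en-1-yl]ethylidene}propane-1,3-diyl diacetate
Product: 13 2-{2-[(1S)-3-(hydroxymethyl)-2,2,4-trimethylcyclohex-3-en-1-yl]ethylidene}propane-1,3-diyl diacetate
Conditions: NaBH4, MeOH, 0 °C
Reagents that add atoms: none
Why: Hydride 1,2-reduction of the enal with NaBH4 at 0 °C should leave the acetates, the alkenes and the remote stereocentre untouched.

Step 7
Reactants: 13 2-{2-[(1S)-3-(hydroxymethyl)-2,2,4-trimethylcyclohex-3-en-1-yl]ethylidene}propane-1,3-diyl diacetate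
Product: 15 {[(5S)-5-{4-acetoxy-3-[(acetoxy)methyl]but-2-en-1-yl}-2,6,6-trimethylcyclohex-1-en-1-yl]methyl}triphenylphosphonium bromide, via allylic bromide 14 (not isolated)
Conditions: CBr4, PPh3, CH2Cl2, 0 °C; then PPh3, toluene, 60 °C
Reagents that add atoms: carbon tetrabromide, BrC(Br)(Br)Br; triphenylphosphine, c1ccc(cc1)P(c1ccccc1)c1ccccc1
Why: Appel reaction to the allylic bromide under neutral conditions, then SN2 quaternisation of PPh3 in the same flask, a sequence that should spare the allylic acetates; no stereocentre is involved.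

Step 8
Reactants: 1 3-methylbut-2-enal; 2 allyl methyl ether
Product: 17 (3S,4S)-3-methoxy-6-methylhepta-1,5-dien-4-ol, via methoxyallylborane 16 (not isolated)
Conditions: 2, s-BuLi, THF, −78 °C; (+)-Ipc2BOMe; BF3·OEt2; then 1, −78 °C; NaOH, H2O2
Reagents that add atoms: none
Why: Same alkoxyallylboration as step 1 with the borane derived from (−)-α-pinene, which should attack the re face and give the (3S,4S) syn isomer.

Step 9
Reactants: 17 (3S,4S)-3-methoxy-6-methylhepta-1,5-dien-4-ol; 5 hex-5-en-2-one
Product: 18 (5E,7S,8S)-8-hydroxy-7-methoxy-10-methylundeca-5,9-dien-2-one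
Conditions: second-generation Grubbs catalyst RuCl2(=CHPh)(PCy3)(H2IMes) (cat.), 5 (excess), CH2Cl2, 40 °C
Reagents that add atoms: none
Why: Same olefin cross-metathesis as step 2 in the mirror-image series, with the (Z) isomer again removed; no stereocentre is formed.

Step 10
Reactants: 18 (5E,7S,8S)-8-hydroxy-7-methoxy-10-methylundeca-5,9-dien-2-one
Product: 21 (5R)-2,6,6-trimethyl-5-(2-oxoethyl)cyclohex-1-ene-1-carbaldehyde, via keto aldehyde 19 (not isolated), via enol ether enal 20 (not isolated)
Conditions: KH, 18-crown-6, THF, 0 °C to rt; then AcOH, piperidine, 60 °C; then 1 M HCl, rt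
Reagents that add atoms: water, O
Why: Same anionic oxy-Cope rearrangement, enamine aldol condensation and enol ether hydrolysis as step 3: chirality transfer from the (7S,8S) glycol and the (5E) alkene through the diequatorial chair should give (5R).

Step 11
Reactants: 21 (5R)-2,6,6-trimethyl-5-(2-oxoethyl)cyclohex-1-ene-1-carbaldehyde
Product: 22 (5R)-2,6,6-trimethyl-5-(3-methylbut-2-en-1-yl)cyclohex-1-ene-1-carbaldehyde
Conditions: i-PrPPh3I, n-BuLi, THF, 0 °C; then 21, −78 °C
Reagents that add atoms: isopropyltriphenylphosphonium iodide, CC(C)[P+](c1ccccc1)(c1ccccc1)c1ccccc1.[I-]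
Why: Wittig reaction with isopropylidenetriphenylphosphorane, which at −78 °C should olefinate only the unhindered aliphatic aldehyde and so complete the 3-methylbut-2-enyl side chain; no stereocentre is formed.

Step 12
Reactants: 22 (5R)-2,6,6-trimethyl-5-(3-methylbut-2-en-1-yl)cyclohex-1-ene-1-carbaldehyde
Product: 23 [(5R)-2,6,6-trimethyl-5-(3-methylbut-2-en-1-yl)cyclohex-1-en-1-yl]methanol
Conditions: NaBH4, MeOH, 0 °C
Reagents that add atoms: none
Why: NaBH4 1,2-reduction of the hindered enal to the allylic alcohol; the trisubstituted alkenes and the stereocentre are untouched.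

Step 13
Reactants: 23 [(5R)-2,6,6-trimethyl-5-(3-methylbut-2-en-1-yl)cyclohex-1-en-1-yl]methanol
Product: 24 {[(5R)-2,6,6-trimethyl-5-(3-methylbut-2-en-1-yl)cyclohex-1-en-1-yl]methyl}triphenylphosphonium bromide
Conditions: PPh3·HBr, MeOH, rt
Reagents that add atoms: triphenylphosphine hydrobromide, [Br-].[PH+](c1ccccc1)(c1ccccc1)c1ccccc1
Why: Phosphonium salt formation with PPh3·HBr (SN1-type substitution through the allylic cation trapped by PPh3), the usual entry to carotenoid Wittig salts; the stereocentre is remote from the cation.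

Step 14
Reactants: 24 {[(5R)-2,6,6-trimethyl-5-(3-methylbut-2-en-1-yl)cyclohex-1-en-1-yl]methyl}triphenylphosphonium bromide; 25 all-E crocetindialdehyde
Product: 27 (all-E,2R)-2-(3-methylbut-2-en-1-yl)-8'-apo-β-caroten-8'-al, via phosphorus ylide 26 (not isolated)
Conditions: 25 (excess), NaOMe, CH2Cl2/MeOH, 0 °C to rt; then cat. I2, hexane, daylight
Reagents that add atoms: none
Why: Wittig reaction of the allylic ylide 26 with one formyl group of the dialdehyde used in excess; iodine-catalysed equilibration should leave the new C7=C8 bond (E) because the (7Z) isomer is crowded by the ring methyl groups; no stereocentre is formed.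

Step 15
Reactants: 27 (all-E,2R)-2-(3-methylbut-2-en-1-yl)-8'-apo-β-caroten-8'-al; 15 {[(5S)-5-{4-acetoxy-3-[(acetoxy)methyl]but-2-en-1-yl}-2,6,6-trimethylcyclohex-1-en-1-yl]methyl}triphenylphosphonium bromide
Product: 30 (all-E,2R,2'S)-2'-[4-hydroxy-3-(hydroxymethyl)but-2-en-1-yl]-2-(3-methylbut-2-en-1-yl)-β,β-carotene (CNP0213288.1), via phosphorus ylide 28 (not isolated), via carotenoid diacetate 29 (not isolated)
Conditions: 15, NaHMDS, THF, −78 °C; then 27, −78 °C to rt; then K2CO3, MeOH, rt; then heptane, reflux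
Reagents that add atoms: none
Why: Second Wittig reaction, then K2CO3-mediated methanolysis of the two acetates and thermal equilibration to the all-E polyene; both ring stereocentres, (2R) and (2'S), are carried in unchanged from 24 and 15.

Compound list

1 | 3-methylbut-2-enal | CC(C)=CC=O | starting material
2 | allyl methyl ether (3-methoxyprop-1-ene) | COCC=C | starting material
3 | (Z)-(3-methoxyprop-2-en-1-yl)diisopinocampheylborane, isopinocampheyl groups from (+)-α-pinene, formed in the flask | CO/C=C\CB([C@@H]1C[C@@H]2C[C@H]([C@H]1C)C2(C)C)[C@@H]1C[C@@H]2C[C@H]([C@H]1C)C2(C)C | intermediate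
4 | (3R,4R)-3-methoxy-6-methylhepta-1,5-dien-4-ol | CO[C@H](C=C)[C@H](O)C=C(C)C | intermediate
5 | hex-5-en-2-one | CC(=O)CCC=C | starting material
6 | (5E,7R,8R)-8-hydroxy-7-methoxy-10-methylundeca-5,9-dien-2-one | CC(=O)CC/C=C/[C@@H](OC)[C@H](O)C=C(C)C | intermediate
7 | (4S)-4-[(E)-2-methoxyethenyl]-3,3-dimethyl-7-oxooctanal, not isolated | O=CCC(C)(C)[C@H](/C=C/OC)CCC(C)=O | intermediate
8 | (5S)-5-[(E)-2-methoxyethenyl]-2,6,6-trimethylcyclohex-1-ene-1-carbaldehyde, not isolated | O=CC1=C(C)CC[C@@H](/C=C/OC)C1(C)C | intermediate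
9 | (5S)-2,6,6-trimethyl-5-(2-oxoethyl)cyclohex-1-ene-1-carbaldehyde | O=CC1=C(C)CC[C@@H](CC=O)C1(C)C | intermediate
10 | (5S)-2,6,6-trimethyl-5-(prop-2-en-1-yl)cyclohex-1-ene-1-carbaldehyde | O=CC1=C(C)CC[C@@H](CC=C)C1(C)C | intermediate
11 | 2-methylidenepropane-1,3-diyl diacetate | CC(=O)OCC(=C)COC(C)=O | starting material
12 | 2-{2-[(1S)-3-formyl-2,2,4-trimethylcyclohex-3-en-1-yl]ethylidene}propane-1,3-diyl diacetate | O=CC1=C(C)CC[C@@H](CC=C(COC(C)=O)COC(C)=O)C1(C)C | intermediate
13 | 2-{2-[(1S)-3-(hydroxymethyl)-2,2,4-trimethylcyclohex-3-en-1-yl]ethylidene}propane-1,3-diyl diacetate | OCC1=C(C)CC[C@@H](CC=C(COC(C)=O)COC(C)=O)C1(C)C | intermediate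
14 | 2-{2-[(1S)-3-(bromomethyl)-2,2,4-trimethylcyclohex-3-en-1-yl]ethylidene}propane-1,3-diyl diacetate, not isolated | BrCC1=C(C)CC[C@@H](CC=C(COC(C)=O)COC(C)=O)C1(C)C | intermediate
15 | {[(5S)-5-{4-acetoxy-3-[(acetoxy)methyl]but-2-en-1-yl}-2,6,6-trimethylcyclohex-1-en-1-yl]methyl}triphenylphosphonium bromide | [Br-].c1ccccc1[P+](c1ccccc1)(c1ccccc1)CC1=C(C)CC[C@@H](CC=C(COC(C)=O)COC(C)=O)C1(C)C | intermediate
16 | (Z)-(3-methoxyprop-2-en-1-yl)diisopinocampheylborane, isopinocampheyl groups from (−)-α-pinene, formed in the flask | CO/C=C\CB([C@H]1C[C@H]2C[C@@H]([C@@H]1C)C2(C)C)[C@H]1C[C@H]2C[C@@H]([C@@H]1C)C2(C)C | intermediate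
17 | (3S,4S)-3-methoxy-6-methylhepta-1,5-dien-4-ol | CO[C@@H](C=C)[C@@H](O)C=C(C)C | intermediate
18 | (5E,7S,8S)-8-hydroxy-7-methoxy-10-methylundeca-5,9-dien-2-one | CC(=O)CC/C=C/[C@H](OC)[C@@H](O)C=C(C)C | intermediate
19 | (4R)-4-[(E)-2-methoxyethenyl]-3,3-dimethyl-7-oxooctanal, not isolated | O=CCC(C)(C)[C@@H](/C=C/OC)CCC(C)=O | intermediate
20 | (5R)-5-[(E)-2-methoxyethenyl]-2,6,6-trimethylcyclohex-1-ene-1-carbaldehyde, not isolated | O=CC1=C(C)CC[C@H](/C=C/OC)C1(C)C | intermediate
21 | (5R)-2,6,6-trimethyl-5-(2-oxoethyl)cyclohex-1-ene-1-carbaldehyde | O=CC1=C(C)CC[C@H](CC=O)C1(C)C | intermediate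
22 | (5R)-2,6,6-trimethyl-5-(3-methylbut-2-en-1-yl)cyclohex-1-ene-1-carbaldehyde | O=CC1=C(C)CC[C@H](CC=C(C)C)C1(C)C | intermediate
23 | [(5R)-2,6,6-trimethyl-5-(3-methylbut-2-en-1-yl)cyclohex-1-en-1-yl]methanol | OCC1=C(C)CC[C@H](CC=C(C)C)C1(C)C | intermediate
24 | {[(5R)-2,6,6-trimethyl-5-(3-methylbut-2-en-1-yl)cyclohex-1-en-1-yl]methyl}triphenylphosphonium bromide | [Br-].c1ccccc1[P+](c1ccccc1)(c1ccccc1)CC1=C(C)CC[C@H](CC=C(C)C)C1(C)C | intermediate
25 | all-E crocetindialdehyde (2,6,11,15-tetramethylhexadeca-2,4,6,8,10,12,14-heptaenedial) | O=C/C(C)=C/C=C/C(C)=C/C=C/C=C(C)/C=C/C=C(C)/C=O | starting material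
26 | ylide of 24, {[(5R)-2,6,6-trimethyl-5-(3-methylbut-2-en-1-yl)cyclohex-1-en-1-yl]methylidene}triphenylphosphorane, not isolated | c1ccccc1P(c1ccccc1)(c1ccccc1)=CC1=C(C)CC[C@H](CC=C(C)C)C1(C)C | intermediate
27 | (all-E,2R)-2-(3-methylbut-2-en-1-yl)-8'-apo-β-caroten-8'-al (C35 aldehyde: ring A joined through an (E) C7=C8 bond to the crocetindialdehyde chain, other end CHO) | CC(C)=CC[C@H]1CCC(C)=C(/C=C/C(C)=C/C=C/C(C)=C/C=C/C=C(C)/C=C/C=C(C)/C=O)C1(C)C | intermediate
28 | ylide of 15, the (5S) diacetate analogue of 26, not isolated | c1ccccc1P(c1ccccc1)(c1ccccc1)=CC1=C(C)CC[C@@H](CC=C(COC(C)=O)COC(C)=O)C1(C)C | intermediate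
29 | (all-E,2R,2'S)-2'-{4-acetoxy-3-[(acetoxy)methyl]but-2-en-1-yl}-2-(3-methylbut-2-en-1-yl)-β,β-carotene, not isolated | CC(C)=CC[C@H]1CCC(C)=C(/C=C/C(C)=C/C=C/C(C)=C/C=C/C=C(C)/C=C/C=C(C)/C=C/C2=C(C)CC[C@@H](CC=C(COC(C)=O)COC(C)=O)C2(C)C)C1(C)C | intermediate
30 | (all-E,2R,2'S)-2'-[4-hydroxy-3-(hydroxymethyl)but-2-en-1-yl]-2-(3-methylbut-2-en-1-yl)-β,β-carotene (CNP0213288.1) | CC(C)=CC[C@H]1CCC(C)=C(/C=C/C(C)=C/C=C/C(C)=C/C=C/C=C(C)/C=C/C=C(C)/C=C/C2=C(C)CC[C@@H](CC=C(CO)CO)C2(C)C)C1(C)C | target

Total step count: 15. Longest linear sequence: 8 steps (steps 1–7 then 15; the ring A branch, steps 8–15, is equally long).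

Steps most likely to fail

Step 3 (and its mirror-image repeat, step 10). The potassium alkoxide may fragment by retro-allylation, or the shift may become stepwise at the fully substituted alkene terminus and erode chirality transfer. The aldol could also take the ketone-enolate course. The fallback sets out from 6 and comes back at 9. The alcohol is silylated (Et3SiCl, imidazole) to triethylsilyl ether F1. A neutral thermal silyloxy-Cope rearrangement (toluene, sealed tube, 180 °C) should then give silyl enol ether F2 with no alkoxide present. Wet piperidinium acetate frees aldehyde 7 and closes the ring to 8, and dilute HCl gives 9.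

Step 5. Self-metathesis of 10 and non-productive cycles may outrun the cross-reaction with the sluggish 1,1-disubstituted partner. The fallback sets out from 9 and comes back at 13. Knoevenagel condensation of the aliphatic aldehyde with dimethyl malonate (TiCl4, pyridine) gives alkylidene malonate F3. i-Bu2AlH reduces the ring aldehyde and both esters to triol F4. Lipase-catalysed acetylation with vinyl acetate should then acetylate the two unhindered allylic hydroxyls and leave the flanked ring carbinol, giving 13.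

Step 14. The dialdehyde may be olefinated at both ends, and the hindered allylic ylide may turn over slowly with (7Z) formation. The fallback sets out from 23 and comes back at 27. Mitsunobu reaction with 1-phenyl-1H-tetrazole-5-thiol (PPh3, diisopropyl azodicarboxylate) gives tetrazolyl sulfide F5. (NH4)6Mo7O24/H2O2 oxidises it to tetrazolyl sulfone F6. Julia–Kocienski olefination of its potassium anion (KHMDS, THF, −78 °C) with an excess of 25 gives 27.

Further compounds

F1 | step 3 | (5E,7R,8R)-7-methoxy-10-methyl-8-[(triethylsilyl)oxy]undeca-5,9-dien-2-one | CC(=O)CC/C=C/[C@@H](OC)[C@H](O[Si](CC)(CC)CC)C=C(C)C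
F2 | step 3 | (5S)-5-[(E)-2-methoxyethenyl]-6,6-dimethyl-8-[(triethylsilyl)oxy]oct-7-en-2-one (E-silyl enol ether) | CC[Si](CC)(CC)O/C=C/C(C)(C)[C@H](/C=C/OC)CCC(C)=O
F3 | step 5 | dimethyl 2-{2-[(1S)-3-formyl-2,2,4-trimethylcyclohex-3-en-1-yl]ethylidene}propanedioate | O=CC1=C(C)CC[C@@H](CC=C(C(=O)OC)C(=O)OC)C1(C)C
F4 | step 5 | 2-{2-[(1S)-3-(hydroxymethyl)-2,2,4-trimethylcyclohex-3-en-1-yl]ethylidene}propane-1,3-diol | OCC1=C(C)CC[C@@H](CC=C(CO)CO)C1(C)C
F5 | step 14 | 5-({[(5R)-2,6,6-trimethyl-5-(3-methylbut-2-en-1-yl)cyclohex-1-en-1-yl]methyl}sulfanyl)-1-phenyl-1H-tetrazole | c1ccccc1-n1nnnc1SCC1=C(C)CC[C@H](CC=C(C)C)C1(C)C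
F6 | step 14 | 5-({[(5R)-2,6,6-trimethyl-5-(3-methylbut-2-en-1-yl)cyclohex-1-en-1-yl]methyl}sulfonyl)-1-phenyl-1H-tetrazole | c1ccccc1-n1nnnc1S(=O)(=O)CC1=C(C)CC[C@H](CC=C(C)C)C1(C)C
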